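**Retrosynthetic overview**
- The target 18 comes from the 8-O-benzyl flavonol 17 by hydrogenolysis, and 17 from the dihydroflavonol 15 by dehydrogenation across C2–C3.
- The strategy rests on ring C, where the C4 ketone sits next to C3 bearing oxygen. This acyloin unit is opened at C3–C4 as an intramolecular carbene-catalysed benzoin between the ring-A aldehyde (C4) and an aliphatic aldehyde (C3) in dialdehyde 14. Ring C is the only ring formed; rings A and B come from the starting materials.
- 14 comes from ester 12 by reduction and re-oxidation. 12 is made by forming the O1–C2 ether bond between salicylaldehyde 9 and α-bromo ester 11.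
- 9 comes from 2,3,4-trimethoxybenzaldehyde 1 by two Baeyer–Villiger/ortho-formylation cycles with a benzylation between them, which tells O8 apart from O1.

Key step: step 10

Remark: the target is achiral, and C2 and C3 of 15 are flattened again in step 11. Compounds 11 to 16 are therefore carried as racemates, and the trans configuration drawn for 15 is the expected major one, not a requirement.

**Route**

Step 1
Reactants: 1 2,3,4-trimethoxybenzaldehyde
Product: 3 2,3,4-trimethoxyphenol, via 2,3,4-trimethoxyphenyl formate 2 (not isolated)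
Conditions: mCPBA, CH2Cl2, 0 °C to rt; then K2CO3 (cat.), MeOH, rt
Reagents that add atoms: mCPBA, OOC(=O)c1cccc(Cl)c1
Why: Baeyer–Villiger (Dakin-type) oxidation, in which the aryl group, made electron-rich by its ortho and para methoxy groups, migrates in preference to hydrogen, and mild methanolysis of formate 2 frees the phenol.

Step 2
Reactants: 3 2,3,4-trimethoxyphenol
Product: 4 2-hydroxy-3,4,5-trimethoxybenzaldehyde
Conditions: (CH2O)n, MgCl2, Et3N, MeCN, reflux
Reagents that add atoms: paraformaldehyde (source of formaldehyde), C=O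
Why: Magnesium-mediated ortho-formylation (Casnati–Skattebøl), in which the magnesium phenoxide delivers formaldehyde to C6, the only free ortho position, and a second formaldehyde accepts hydride from the salicyl alcohol to give the aldehyde.

Step 3
Reactants: 4 2-hydroxy-3,4,5-trimethoxybenzaldehyde; 5 benzyl bromide
Product: 6 2-(benzyloxy)-3,4,5-trimethoxybenzaldehyde
Conditions: K2CO3, DMF, 60 °C
Reagents that add atoms: none
Why: Williamson ether synthesis, in which the phenoxide of 4 displaces bromide from the benzylic halide and so masks the oxygen that becomes O8 of the target.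

Step 4
Reactants: 6 2-(benzyloxy)-3,4,5-trimethoxybenzaldehyde
Product: 8 2-(benzyloxy)-3,4,5-trimethoxyphenol, via 2-(benzyloxy)-3,4,5-trimethoxyphenyl formate 7 (not isolated)
Conditions: mCPBA, CH2Cl2, 0 °C to rt; then K2CO3 (cat.), MeOH, rt
Reagents that add atoms: mCPBA, OOC(=O)c1cccc(Cl)c1
Why: A second Baeyer–Villiger oxidation, again driven by migration of a ring with ortho and para alkoxy donors, under which the benzyl ether is inert to the peracid and to the methanolysis.

Step 5
Reactants: 8 2-(benzyloxy)-3,4,5-trimethoxyphenol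
Product: 9 3-(benzyloxy)-2-hydroxy-4,5,6-trimethoxybenzaldehyde
Conditions: (CH2O)n, MgCl2, Et3N, MeCN, reflux
Reagents that add atoms: paraformaldehyde (source of formaldehyde), C=O
Why: Magnesium-mediated ortho-formylation at the single unsubstituted ring position, which lies ortho to the phenol, so no regiochemical question arises.

Step 6
Reactants: 10 methyl 2-(4-methoxyphenyl)acetate
Product: 11 methyl 2-bromo-2-(4-methoxyphenyl)acetate (racemic)
Conditions: NBS, AIBN (cat.), PhCF3, reflux
Reagents that add atoms: N-bromosuccinimide, BrN1C(=O)CCC1=O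
Why: Wohl–Ziegler radical bromination at the C–H that is both benzylic and alpha to the ester, with the nonpolar medium holding back ionic bromination of the anisole ring.

Step 7
Reactants: 9 3-(benzyloxy)-2-hydroxy-4,5,6-trimethoxybenzaldehyde; 11 methyl 2-bromo-2-(4-methoxyphenyl)acetate
Product: 12 methyl 2-[2-(benzyloxy)-6-formyl-3,4,5-trimethoxyphenoxy]-2-(4-methoxyphenyl)acetate (racemic)
Conditions: K2CO3, DMF, 0 °C to rt
Reagents that add atoms: none
Why: Williamson-type O-alkylation, in which the phenoxide of 9 displaces the activated secondary benzylic bromide to form the O1–C2 bond, while mild base at room temperature keeps the ester enolate from adding to the ortho formyl group; the C2 stereocentre forms as a racemate.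

Step 8
Reactants: 12 methyl 2-[2-(benzyloxy)-6-formyl-3,4,5-trimethoxyphenoxy]-2-(4-methoxyphenyl)acetate
Product: 13 2-[2-(benzyloxy)-6-(hydroxymethyl)-3,4,5-trimethoxyphenoxy]-2-(4-methoxyphenyl)ethan-1-ol (racemic)
Conditions: LiAlH4, THF, 0 °C
Reagents that add atoms: none
Why: Hydride reduction with LiAlH4 takes the ester and the aryl aldehyde to the two primary alcohols in one operation and leaves the aryl and benzyl ethers untouched.

Step 9
Reactants: 13 2-[2-(benzyloxy)-6-(hydroxymethyl)-3,4,5-trimethoxyphenoxy]-2-(4-methoxyphenyl)ethan-1-ol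
Product: 14 3-(benzyloxy)-4,5,6-trimethoxy-2-[1-(4-methoxyphenyl)-2-oxoethoxy]benzaldehyde (racemic)
Conditions: Dess–Martin periodinane, CH2Cl2, 0 °C to rt; crude product used at once
Reagents that add atoms: none
Why: Dess–Martin oxidation converts the benzylic and the aliphatic primary alcohol to aldehydes under non-basic conditions, which spares the easily enolised alpha-aryl aldehyde.

Step 10
Reactants: 14 3-(benzyloxy)-4,5,6-trimethoxy-2-[1-(4-methoxyphenyl)-2-oxoethoxy]benzaldehyde
Product: 15 trans-8-(benzyloxy)-3-hydroxy-5,6,7-trimethoxy-2-(4-methoxyphenyl)chroman-4-one (racemic; the (2R,3R) enantiomer is drawn)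
Conditions: 2-(pentafluorophenyl)-6,7-dihydro-5H-pyrrolo[2,1-c][1,2,4]triazol-2-ium tetrafluoroborate (15 mol%), i-Pr2NEt (15 mol%), toluene, rt, argon
Reagents that add atoms: none
Why: Proposed new method: the triazolylidene adds reversibly to the ring-A aldehyde of 14, proton transfer gives the carbene-bound Breslow enaminol, its nucleophilic carbon (future C4) attacks the tethered aliphatic aldehyde carbon (future C3), and collapse of the adduct releases the carbene and the 3-hydroxy-4-ketone; the closest known reaction type is the carbene-catalysed intramolecular crossed benzoin of salicylaldehyde-derived keto aldehydes to 3-hydroxychroman-4-ones, extended here from a ketone to an aldehyde acceptor. Ring C closes in the 6-exo-trig mode. The new C3 stereocentre is set by substrate control from C2 in a chair-like transition state with the 4-methoxyphenyl group pseudo-equatorial, and base-mediated equilibration through the enediol should further favour the diequatorial trans isomer, although either epimer serves because step 11 removes both centres. The step needs chemoselectivity between the two aldehydes: the aliphatic aldehyde is alpha-branched and therefore slow to form a Breslow intermediate, so it should act as the acceptor, and if the roles invert, the 4-hydroxy-3-ketone regioisomer leads to the same dione in step 11. The one pathway that does not converge is expulsion of the ring-A aryloxide from a Breslow intermediate at the aliphatic aldehyde; this aryloxide is only a moderate leaving group, since its four alkoxy donors offset the ortho formyl group, and the expulsion is held back by the fast intramolecular addition, by the nonpolar solvent, which disfavours charge separation, and by the catalytic amount of weak base.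

Step 11
Reactants: 15 trans-8-(benzyloxy)-3-hydroxy-5,6,7-trimethoxy-2-(4-methoxyphenyl)chroman-4-one
Product: 17 8-(benzyloxy)-3-hydroxy-5,6,7-trimethoxy-2-(4-methoxyphenyl)-4H-chromen-4-one, via 8-(benzyloxy)-5,6,7-trimethoxy-2-(4-methoxyphenyl)chromane-3,4-dione 16 (not isolated)
Conditions: I2, KOAc, AcOH, 100 °C
Reagents that add atoms: none
Why: Iodine-mediated dehydrogenation of a dihydroflavonol, in which acetate-promoted enolisation and iodination at C3, loss of HI to dione 16 and enolisation through the C2–H give the aromatic 3-hydroxy-4-pyranone and remove both stereocentres.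

Step 12
Reactants: 17 8-(benzyloxy)-3-hydroxy-5,6,7-trimethoxy-2-(4-methoxyphenyl)-4H-chromen-4-one
Product: 18 3,8-dihydroxy-5,6,7-trimethoxy-2-(4-methoxyphenyl)-4H-chromen-4-one
Conditions: H2 (1 atm), Pd/C, EtOAc/MeOH, rt
Reagents that add atoms: none
Why: Catalytic hydrogenolysis of the benzyl aryl ether over Pd/C at ambient pressure, under which the flavonol double bond and the methyl ethers should persist.

**Compound list**

1 | 2,3,4-trimethoxybenzaldehyde | COc1ccc(C=O)c(OC)c1OC | starting material
2 | 2,3,4-trimethoxyphenyl formate | COc1ccc(OC=O)c(OC)c1OC | intermediate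
3 | 2,3,4-trimethoxyphenol | COc1ccc(O)c(OC)c1OC | intermediate
4 | 2-hydroxy-3,4,5-trimethoxybenzaldehyde | COc1cc(C=O)c(O)c(OC)c1OC | intermediate
5 | benzyl bromide | BrCc1ccccc1 | starting material
6 | 2-(benzyloxy)-3,4,5-trimethoxybenzaldehyde | COc1cc(C=O)c(OCc2ccccc2)c(OC)c1OC | intermediate
7 | 2-(benzyloxy)-3,4,5-trimethoxyphenyl formate | COc1cc(OC=O)c(OCc2ccccc2)c(OC)c1OC | intermediate
8 | 2-(benzyloxy)-3,4,5-trimethoxyphenol | COc1cc(O)c(OCc2ccccc2)c(OC)c1OC | intermediate
9 | 3-(benzyloxy)-2-hydroxy-4,5,6-trimethoxybenzaldehyde | COc1c(C=O)c(O)c(OCc2ccccc2)c(OC)c1OC | intermediate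
10 | methyl 2-(4-methoxyphenyl)acetate | COC(=O)Cc1ccc(OC)cc1 | starting material
11 | methyl 2-bromo-2-(4-methoxyphenyl)acetate (racemic) | COC(=O)C(Br)c1ccc(OC)cc1 | intermediate
12 | methyl 2-[2-(benzyloxy)-6-formyl-3,4,5-trimethoxyphenoxy]-2-(4-methoxyphenyl)acetate (racemic) | COC(=O)C(Oc1c(OCc2ccccc2)c(OC)c(OC)c(OC)c1C=O)c1ccc(OC)cc1 | intermediate
13 | 2-[2-(benzyloxy)-6-(hydroxymethyl)-3,4,5-trimethoxyphenoxy]-2-(4-methoxyphenyl)ethan-1-ol (racemic) | OCC(Oc1c(OCc2ccccc2)c(OC)c(OC)c(OC)c1CO)c1ccc(OC)cc1 | intermediate
14 | 3-(benzyloxy)-4,5,6-trimethoxy-2-[1-(4-methoxyphenyl)-2-oxoethoxy]benzaldehyde (racemic) | COc1ccc(cc1)C(C=O)Oc1c(OCc2ccccc2)c(OC)c(OC)c(OC)c1C=O | intermediate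
15 | trans-8-(benzyloxy)-3-hydroxy-5,6,7-trimethoxy-2-(4-methoxyphenyl)chroman-4-one (racemic; (2R,3R) enantiomer drawn) | COc1ccc(cc1)[C@@H]2[C@H](C(=O)c3c(OC)c(OC)c(OC)c(OCc4ccccc4)c3O2)O | intermediate
16 | 8-(benzyloxy)-5,6,7-trimethoxy-2-(4-methoxyphenyl)chromane-3,4-dione (racemic) | COc1ccc(cc1)C1Oc2c(OCc3ccccc3)c(OC)c(OC)c(OC)c2C(=O)C1=O | intermediate
17 | 8-(benzyloxy)-3-hydroxy-5,6,7-trimethoxy-2-(4-methoxyphenyl)-4H-chromen-4-one | COc1ccc(cc1)-c1oc2c(OCc3ccccc3)c(OC)c(OC)c(OC)c2c(=O)c1O | intermediate
18 | 3,8-dihydroxy-5,6,7-trimethoxy-2-(4-methoxyphenyl)-4H-chromen-4-one | COc1ccc(-c2oc3c(O)c(OC)c(OC)c(OC)c3c(=O)c2O)cc1 | target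

**Step count**

Total: 12 steps. Longest linear sequence: 11 steps (steps 1 to 5 and 7 to 12, from 1 to 18); step 6 is a one-step branch.

**Steps most likely to fail**

1. Step 10 (Proposed new method). The carbene may engage the aliphatic aldehyde instead of the ring-A aldehyde, and the Breslow intermediate formed there may expel the ring-A aryloxide in an internal redox that ends in an aryl ester. Base-induced enolisation of the alpha-aryl aldehyde with 5-exo aldol closure onto the ring-A aldehyde is a second possible loss. Fallback by known chemistry, setting out from 9 and returning at 15: protection of the phenol of 9 (MOMCl, i-Pr2NEt, CH2Cl2) gives 3-(benzyloxy)-4,5,6-trimethoxy-2-(methoxymethoxy)benzaldehyde F1. Addition of MeMgBr in THF gives 1-[3-(benzyloxy)-4,5,6-trimethoxy-2-(methoxymethoxy)phenyl]ethan-1-ol F2. Dess–Martin oxidation gives 1-[3-(benzyloxy)-4,5,6-trimethoxy-2-(methoxymethoxy)phenyl]ethan-1-one F3. Claisen–Schmidt condensation with 4-methoxybenzaldehyde (KOH, EtOH) gives (E)-1-[3-(benzyloxy)-4,5,6-trimethoxy-2-(methoxymethoxy)phenyl]-3-(4-methoxyphenyl)prop-2-en-1-one F4. Weitz–Scheffer epoxidation (H2O2, NaOH, MeOH) gives trans-[3-(benzyloxy)-4,5,6-trimethoxy-2-(methoxymethoxy)phenyl][3-(4-methoxyphenyl)oxiran-2-yl]methanone F5. HCl in MeOH then removes the acetal, and the freed phenol opens the epoxide at the benzylic carbon, which the 4-methoxyphenyl group activates, to close ring C as the trans dihydroflavonol 15. The route continues at step 11.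

2. Step 9. The dialdehyde may be lost during oxidation and work-up through enolisation of the alpha-aryl, alpha-aryloxy aldehyde, intramolecular aldol closure, hydrate formation or air oxidation. Fallback, setting out from 12 and returning at 14, which reaches the aldehyde by reduction from the acid oxidation level under neutral conditions and leaves the ring-A aldehyde in place: saponification of 12 (LiOH, THF/H2O) gives 2-[2-(benzyloxy)-6-formyl-3,4,5-trimethoxyphenoxy]-2-(4-methoxyphenyl)acetic acid F6. Coupling with ethanethiol (EDC hydrochloride, DMAP, CH2Cl2) gives S-ethyl 2-[2-(benzyloxy)-6-formyl-3,4,5-trimethoxyphenoxy]-2-(4-methoxyphenyl)ethanethioate F7. Fukuyama reduction (Et3SiH, Pd/C, acetone, rt) should then deliver 14 for direct use in step 10.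

3. Step 7. The hindered, hydrogen-bonded phenoxide may react slowly, so that the labile benzylic bromide is consumed by solvolysis or elimination, or the ester enolate of the product may add to the neighbouring formyl group. Fallback, setting out from 9 and returning at 12: Mitsunobu etherification of 9 with commercial methyl 2-hydroxy-2-(4-methoxyphenyl)acetate (PPh3, DIAD, THF, 0 °C to rt) forms the same O1–C2 bond by activating the alcohol in place of displacing a halide, under neutral conditions and without bromide 11. This fallback forms no new compound (F0).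

**Further compounds**

F1 | step 10 | 3-(benzyloxy)-4,5,6-trimethoxy-2-(methoxymethoxy)benzaldehyde | COCOc1c(C=O)c(OC)c(OC)c(OC)c1OCc1ccccc1
F2 | step 10 | 1-[3-(benzyloxy)-4,5,6-trimethoxy-2-(methoxymethoxy)phenyl]ethan-1-ol (racemic) | COCOc1c(C(C)O)c(OC)c(OC)c(OC)c1OCc1ccccc1
F3 | step 10 | 1-[3-(benzyloxy)-4,5,6-trimethoxy-2-(methoxymethoxy)phenyl]ethan-1-one | COCOc1c(C(C)=O)c(OC)c(OC)c(OC)c1OCc1ccccc1
F4 | step 10 | (E)-1-[3-(benzyloxy)-4,5,6-trimethoxy-2-(methoxymethoxy)phenyl]-3-(4-methoxyphenyl)prop-2-en-1-one | COCOc1c(C(=O)/C=C/c2ccc(OC)cc2)c(OC)c(OC)c(OC)c1OCc1ccccc1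
F5 | step 10 | trans-[3-(benzyloxy)-4,5,6-trimethoxy-2-(methoxymethoxy)phenyl][3-(4-methoxyphenyl)oxiran-2-yl]methanone (racemic) | COCOc1c(C(=O)[C@H]2O[C@@H]2c2ccc(OC)cc2)c(OC)c(OC)c(OC)c1OCc1ccccc1
F6 | step 9 | 2-[2-(benzyloxy)-6-formyl-3,4,5-trimethoxyphenoxy]-2-(4-methoxyphenyl)acetic acid (racemic) | OC(=O)C(Oc1c(OCc2ccccc2)c(OC)c(OC)c(OC)c1C=O)c1ccc(OC)cc1
F7 | step 9 | S-ethyl 2-[2-(benzyloxy)-6-formyl-3,4,5-trimethoxyphenoxy]-2-(4-methoxyphenyl)ethanethioate (racemic) | CCSC(=O)C(Oc1c(OCc2ccccc2)c(OC)c(OC)c(OC)c1C=O)c1ccc(OC)cc1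
F0 | step 7 | none | none
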